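A free target molecule at 70 °C makes 0.540 turnovers toward the isomer of the product in 2.5 min, counted as rate constant times time, so the four recipes differ in how much of that clock their target lives through.

| flask | starting material | reagent | temperature | time | remark |
|---|---|---|---|---|---|
| oak | 20 mM (fed, over 2.0 min) | 20.0 mM | 70 °C | 2.5 min | all else is in the flask from the start; the feed brings no volume worth counting |
| cedar | 20 mM | 20.0 mM (fed, over 12 s) | 70 °C | 2.5 min | all else is in the flask from the start; the feed brings no volume worth counting |
| birch | 20 mM | 20.0 mM (fed, over 2.0 min) | 70 °C | 2.5 min | all else is in the flask from the start; the feed brings no volume worth counting |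
| maple | 20 mM | 20.0 mM (fed, over 2.0 min) |  | 2.5 min | the addition at 40 °C, then warmed to 70 °C; the feed brings no volume worth counting |

* the flask with the highest share of target in target plus isomer of the product ("all alike" if they lie within 1.5 percentage points) (oak / cedar / birch / maple / all alike)
* share of target in target plus isomer of the product at the end, oak
* share of target in target plus isomer of the product at the end, cedar
* share of target in target plus isomer of the product at the end, birch
* share of target in target plus isomer of the product at the end, maple

- in percentages every species weighs as the starting material in it: one idle adduct counts as two
- for target the idle adduct is counted in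
- all constants are for 70 °C and move with temperature by the activation energies and enthalpies
- in an amount of target, one idle adduct counts as one target

    starting material → intermediate A (k1 = 0.0064 s⁻¹, Ea1 = 99.0 kJ mol⁻¹)
    reagent + intermediate A → target (k2 = 0.075 M⁻¹ s⁻¹, Ea2 = 63.0 kJ mol⁻¹)
    reagent + intermediate A ⇌ intermediate B (K3 = 9.7 M⁻¹, k3 = 0.018 M⁻¹ s⁻¹, Ea3 = 76.0 kJ mol⁻¹, ΔH3 = 6.00 kJ mol⁻¹)
    starting material + target ⇌ idle adduct, settled at all times (K4 = 60 M⁻¹, ΔH4 = 22.0 kJ mol⁻¹)
    target ⇌ isomer of the product (K5 = 15, k5 = 0.0036 s⁻¹, Ea5 = 111 kJ mol⁻¹, ΔH5 = −11.0 kJ mol⁻¹)
    (constants at 70 °C)

We reckon cedar first, in slow motion. In the first instants its reagent is in by 12 s, a feed far shorter than the run, and starting material begins turning into intermediate A at 0.0064 s⁻¹. In the middle intermediate A piles up, because the second step, the rate-limiting step for target, would need 11.1 min to consume it, longer than the run. The rate of target therefore climbs roughly with time, and we take the average target in cedar to be aged a third of the run, 50.0 s. Near the end [starting material] is 7.66 mM, and at that level the idle adduct holds part of the target away from isomerisation, leaving a free share of 68.5%. The isomer count is the rate constant of isomerisation times free share times mean age, the part of the target lost to the isomer: 0.123. We drop the return step, whose rate constant is 15 times smaller. Cedar then gets 87.7%.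

In oak the starting material is fed, and in birch the reagent; either feed adds a second ramp under the rate, so we take the mean age as a quarter of the run. Oak ends near 11.5 mM of starting material, with a count of 0.0798 and a share of 92.0%. Birch keeps cedar's free share, giving 90.8%. We treat maple's cold addition as a pause, so its clock covers 30.0 s, of which a third counts. With 16.5 mM of starting material, maple gets 98.2%, higher than the other three.

The forecast gives 92.5% for oak, 87.5% for cedar, 91.5% for birch and 97.5% for maple, and names maple, holding that “cedar's early reagent gives the oldest target”. It keeps our order, but our oak and birch lie lower, our maple lies higher, and our cedar stands about level with it.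

The run gives 92.1% for oak, 88.4% for cedar, 90.8% for birch and 97.9% for maple, so maple stands highest, with target at 0.511% of the charge, and the forecast holds. Cedar's isomer part of 11.6% stands beside our count of 0.123. For maple read at 6.0 min, the count with 4.02 mM of starting material is 0.232, which gives 76.8% against 78.6% in the run. Cedar is not at rest at 2.50 min, with 37.0% of its starting material left: at 25.0 min its share is 15.5%, with intermediate A still at 34.0%.

The numbers of this flask are invented; the rest is arithmetic.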